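**Remark:** compounds 12 and 13 are each treated as one compound although both equilibrate with enol forms (13 also with its ring-closed hemiketal). The CH(OMe) carbon between the two carbonyl groups is therefore racemic, labile and needs no control. No error was found in the structures of the key-step precursors or product, so they are used unchanged.

## Structural features

- The target 14 is a flavone: benzene ring A is fused to the 4-pyranone ring C, and ring B is attached to C2 through the C2–C1' bond.
- Every position of ring A is substituted (C5 OH, C6 OMe, C7 OH, C8 OMe, C8a O1, C4a bonded to C4). Ring C carries the C4 carbonyl and a 3-methoxy group. Ring B has methoxy groups at C2' and C4' and a hydroxyl at C5'.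
- There is no stereocentre, so none stand next to each other. The only stereogenic carbon met on the way, C3 as CH(OMe) in the open-chain diketone, is enolisable and becomes sp2 on ring closure.
- The fragile parts are the three free phenols on very electron-rich rings, which oxidise easily in base and air. The five methyl ethers must stay distinct from the three hydroxyls, which rules out any late global demethylation.
- The real difficulty is twofold: sorting eight oxygen substituents into five methyl ethers and three hydroxyls, and forming the C4–C4a bond at a ring carbon whose two neighbours, C5 and C8a, both carry oxygen.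
- With the same group on O1 and O5, ring A is symmetric about the axis through C4a and C7 (C5 equals C8a, C6 equals C8). A precursor then has one ring CH, at the future C4a, and either ortho oxygen can become O1.
- The key step uses this symmetry together with the fact that C4 is a single carbonyl carbon between C4a and the methoxy-bearing C3. C4 enters as carbon monoxide between an aryl iodide at C4a and an enolate carbon at C3.

## Logic of the disconnections

**14 to 13.** The enol-ether bond O1–C2 of ring C is cut. This opens the pyranone to a C2–C3–C4 dicarbonyl chain on C4a and removes the only ring that is formed late. In 13 the two hydroxyls ortho to the C4 carbonyl are equivalent, so the choice of O1 disappears. The forward step must dehydrate in one direction only; ring B has OMe, not OH, at C2', so only a ring A oxygen can add to the C2 carbonyl.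

**13 to 12.** The four O–H bonds are traced back to O–benzyl bonds. One kind of protecting group for all three free hydroxyls and for O1 allows a single hydrogenolysis and keeps the methyl ethers untouched. The demand is that hydrogenolysis spares the two aryl ketones and that the benzyl ethers survive strong base and palladium in the step before.

**12 to 4, 11 and 10.** The bonds C4a–C4 and C4–C3 on both sides of the C4 carbonyl are cut. This is the largest simplification of the route: two arenes of similar size and a one-carbon unit, with no acyl substitution at a crowded carbonyl. The forward step must insert 11 before any coupling and must acylate the enolate of 10 on carbon. Because 12 is more acidic than 10, two equivalents of 10 and of base are planned.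

**4 to 3.** The C4a–I bond is cut. 3 has a single ring CH, flanked by two benzyloxy groups and para to the third, so iodination needs no regiocontrol.

**3 to 2.** The two aryl C–OMe bonds at the future C6 and C8 are traced back to C–Br bonds. Both oxygens are introduced in one operation, where a formylation, oxidation and methylation sequence would need three operations per oxygen. The demand is a copper-mediated substitution at bromides that each have two ortho substituents.

**2 to 1.** The two C–Br bonds are cut. 1 is commercial and threefold symmetric, so the first two brominations cannot give isomers; only the degree of bromination has to be controlled by stoichiometry.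

**10 to 8 and 9.** The bond between C1' of ring B and the ketone carbon (the future C2) is cut. The position para to one methoxy and ortho to the other is the most nucleophilic of 8, so the acylation is regioselective. The demand is a Lewis acid mild enough for the benzyl ether and for the α-alkoxy acyl chloride.

**8 to 7, and 7 to 5 through 6.** The O–benzyl bond is cut, then the C5'–O bond is traced back to the C–CHO bond of 5. The aldehyde of a cheap commodity arene marks the carbon that must carry oxygen. The forward oxidation relies on aryl migration in an electron-rich benzaldehyde.

## Other disconnections considered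

**Alternative 1:** The cut runs through C4–C4a and O1–C2, so ring C closes in one operation from the unprotected symmetric triol 2,4-dimethoxybenzene-1,3,5-triol (A1) and the ring B α-methoxy-β-ketoester ethyl 3-[5-(benzyloxy)-2,4-dimethoxyphenyl]-2-methoxy-3-oxopropanoate (A2). In the forward key step the two would be heated without catalyst (a Simonis-type thermal condensation). The single ring CH of A1 would be acylated by the ester carbon and a neighbouring hydroxyl would condense with the ketone, giving the 5'-O-benzyl flavone A3; one hydrogenolysis would then lead to 14.

- In favour: it reads the symmetry of ring A exactly as the chosen plan does (equal). It needs no protecting group on ring A at the key stage, no transition metal and no toxic gas (better). Both bonds of ring C form at once at the flavone oxidation level. A1 and A2 would be one step each from 3 and 10.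
- Against, here: A1 is a pentaoxygenated phenol that oxidises readily and would have to withstand temperatures above 200 °C. An α-substituted β-ketoester with a hindered, electron-rich aroyl group is a sluggish partner. The condensation also has a second manifold (Pechmann mode: ring carbon to ketone, oxygen to ester) that leads to a 4-arylcoumarin skeleton, and nothing in the substrates decides between the two.
- Comparison: on structure the plans are equivalent. On mechanism, the alternative forms the crowded C4–C4a bond by uncatalysed acyl substitution under forcing conditions; the chosen plan forms it by CO insertion at a metal at 80 °C and fixes the chromone connectivity before any ring closes. On step economy the alternative needs nine operations against eight, which is essentially equal. The chosen plan is preferred for control, not for brevity.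

**Alternative 2:** The cuts are C3–C4 and C2=C3. C3 with its methoxy group would come from methoxymethylenetriphenylphosphorane (A5). The rest would come from the ring A acid chloride 2,4-bis(benzyloxy)-6-{[5-(benzyloxy)-2,4-dimethoxybenzoyl]oxy}-3,5-dimethoxybenzoyl chloride (A4), which carries the ring B aroyl group as an ester on the oxygen that becomes O1. In the forward key step two equivalents of A5 would C-acylate at the acid chloride and deprotonate the resulting phosphonium salt to an acyl ylide. This would olefinate the neighbouring ester carbonyl intramolecularly (ester Wittig reaction) and close ring C as the tri-O-benzyl flavone A6; hydrogenolysis would give 14.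

- In favour: the flavone arrives at the correct oxidation level without a dehydration step. The conditions are non-acidic and spare every ether, and no CO or palladium is needed (better). C3 with its OMe comes from a simple one-carbon reagent (equal to CO in convergence).
- Against, here: the first bond forms by acyl substitution at a carbonyl flanked by two ortho oxygen substituents, which is the event the chosen plan avoids. A5 is a basic, non-stabilised ylide that may attack the less hindered aryl ester of A4 instead. Olefination of an ester carbonyl by an α-methoxy acyl ylide is a demanding Wittig reaction. A4 also breaks the symmetry of ring A: its two ortho oxygens must be differentiated and a carboxyl group installed, which costs several more operations.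
- Comparison: on structure the alternative gives up the symmetry that makes 4 easy to prepare. On mechanism both plans flank C4 with two new bonds, but the alternative depends on two consecutive additions to hindered or deactivated carbonyl groups. Step economy is worse before the key step and equal after it (one deprotection against one telescoped deprotection and cyclisation).

**Alternative 3:** Ring A itself would be the last ring made. The cut is C4a–C5 (and, one step earlier, C8–C8a), which traces ring A back to the cyclobutenone 2-[5-(benzyloxy)-2,4-dimethoxyphenyl]-6-[2-(benzyloxy)-1,3-dimethoxy-4-oxocyclobut-2-en-1-yl]-3-methoxy-4H-pyran-4-one (A7, racemic). A7 would come from the 6-metalated form of the pyranone 2-[5-(benzyloxy)-2,4-dimethoxyphenyl]-3-methoxy-4H-pyran-4-one (A10) and the mixed squarate 3-(benzyloxy)-4-methoxycyclobut-3-ene-1,2-dione (A9), followed by O-methylation. In the forward key step, thermolysis of A7 would open the four-membered ring to a dienylketene, which would close by 6π electrocyclisation onto the CH carbon of the pyranone. Tautomerisation would give A8 with ring A complete, 5-OH free and 7-O benzylated.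

- In favour: every oxygen of ring A is placed by the cyclobutenone, with no electrophilic substitution on a crowded arene. The step is thermal and needs no reagent, metal or CO (better). The 5-OH emerges free and distinct from 7-O, a differentiation the chosen plan cannot offer, although 14 does not need it.
- Against, here: the addition of metalated A10 to A9 must choose between two carbonyl groups that differ only in OMe against OBn on the neighbouring carbon, and no bias can be argued. A10 needs its own multistep synthesis and a regioselective metalation at C6. The electrocyclisation must engage a double bond of an electron-poor pyranone. The symmetry of ring A is not used at all.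
- Comparison: on structure the alternative treats a symmetric ring as unsymmetrical and pays with a regiochemical problem at A9. On mechanism its concerted cascade, once A7 is in hand, is on a par with or better than a palladium cycle in robustness. On step economy it is clearly longer (separate syntheses of A9 and A10, addition, methylation, thermolysis, hydrogenolysis).

Key step: step 7

## Route

Step 1
Reactants: 1 1,3,5-tris(benzyloxy)benzene
Product: 2 1,3,5-tris(benzyloxy)-2,4-dibromobenzene
Conditions: NBS (2.05 equiv), CH2Cl2–MeCN, 0 °C → rt, dark
Reagents that add atoms: N-bromosuccinimide, O=C1CCC(=O)N1Br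
Why: Electrophilic aromatic bromination; each ring CH of 1 is ortho or para to three benzyloxy groups, so two brominations are fast, while the third is slowed by the two bromines already present and is held back by stoichiometry. The pendant phenyl rings are not activated.

Step 2
Reactants: 2 1,3,5-tris(benzyloxy)-2,4-dibromobenzene
Product: 3 1,3,5-tris(benzyloxy)-2,4-dimethoxybenzene
Conditions: NaOMe (25% in MeOH, 10 equiv), CuBr (0.3 equiv), DMF, 100 °C, N2
Reagents that add atoms: sodium methoxide, [Na+].[O-]C
Why: Ullmann-type copper-catalysed methoxylation of aryl bromides; a copper methoxide formed from CuBr and NaOMe exchanges each bromide for methoxide, a reaction type that tolerates electron-rich bromides with two ortho substituents. Benzyl ethers and the lone ring C–H are inert to methoxide, and the two bromides are equivalent in environment.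

Step 3
Reactants: 3 1,3,5-tris(benzyloxy)-2,4-dimethoxybenzene
Product: 4 1,3,5-tris(benzyloxy)-2-iodo-4,6-dimethoxybenzene
Conditions: NIS (1.1 equiv), CF3CO2H (0.2 equiv), MeCN, 0 °C → rt
Reagents that add atoms: N-iodosuccinimide, O=C1CCC(=O)N1I
Why: Electrophilic aromatic iodination at the only ring CH, which is ortho to two benzyloxy groups and para to the third; no regioisomer or over-iodination on this ring is possible.

Step 4
Reactants: 5 2,4-dimethoxybenzaldehyde
Product: 7 2,4-dimethoxyphenol, via 2,4-dimethoxyphenyl formate 6 (not isolated)
Conditions: mCPBA (1.2 equiv), CH2Cl2, 0 °C → rt; aq. Na2S2O3/NaHCO3 wash; then K2CO3 (0.2 equiv), MeOH, rt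
Reagents that add atoms: 3-chloroperbenzoic acid (mCPBA), OOC(=O)c1cccc(Cl)c1
Why: Baeyer–Villiger (Dakin-type) oxidation; the aryl group, made electron-rich by the ortho and para methoxy groups, migrates in the Criegee adduct in preference to hydride and gives formate 6. Mild base-catalysed methanolysis then releases phenol 7.

Step 5
Reactants: 7 2,4-dimethoxyphenol
Product: 8 1-(benzyloxy)-2,4-dimethoxybenzene
Conditions: BnBr (1.1 equiv), K2CO3 (1.5 equiv), DMF, 50 °C
Reagents that add atoms: benzyl bromide, BrCc1ccccc1
Why: Williamson ether synthesis; the phenoxide displaces bromide from the benzylic carbon, and no other nucleophilic site is present.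

Step 6
Reactants: 8 1-(benzyloxy)-2,4-dimethoxybenzene; 9 methoxyacetyl chloride
Product: 10 1-[5-(benzyloxy)-2,4-dimethoxyphenyl]-2-methoxyethan-1-one
Conditions: SnCl4 (1.2 equiv), CH2Cl2, −20 → 0 °C
Reagents that add atoms: none
Why: Friedel–Crafts acylation; C5 of 8 is para to the 2-methoxy and ortho to the 4-methoxy group and is the only position activated by two donors without lying between two substituents. SnCl4 at low temperature is chosen to spare the benzyl ether and the α-alkoxy acyl chloride, and the new ketone deactivates the ring against a second acylation.

Step 7
Reactants: 4 1,3,5-tris(benzyloxy)-2-iodo-4,6-dimethoxybenzene; 10 1-[5-(benzyloxy)-2,4-dimethoxyphenyl]-2-methoxyethan-1-one; 11 carbon monoxide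
Product: 12 1-[5-(benzyloxy)-2,4-dimethoxyphenyl]-2-methoxy-3-[2,4,6-tris(benzyloxy)-3,5-dimethoxyphenyl]propane-1,3-dione (racemic, enolisable)
Conditions: Pd(dba)2 (5 mol %), Xantphos (5 mol %), 10 (2.1 equiv), NaN(SiMe3)2 (2.0 equiv), CO (1 atm), dioxane, 80 °C; then aq. NH4Cl
Reagents that add atoms: none
Why: Oxidative addition of the C–I bond of 4 to zerovalent palladium (from Pd(dba)2 and the bisphosphine Xantphos) gives an arylpalladium iodide whose metal is wedged between two benzyloxy groups; migratory insertion of CO moves the metal one atom away from the ring, relieves that crowding and forms the C4a–C4 bond as an aroyl complex of divalent palladium. The sodium enolate of 10, formed in the same pot by NaN(SiMe3)2, replaces iodide and binds through carbon, and reductive elimination forms the C4–C3 bond and returns zerovalent palladium. The closest known reaction type is the palladium-catalysed carbonylative α-arylation of ketones with aryl iodides to 1,3-diketones, applied here to a doubly ortho-substituted iodide and an α-methoxy ketone. No ring is closed in this step. The CH(OMe) carbon of 12 is formally stereogenic, but it lies between two carbonyl groups, is formed racemic, is configurationally labile and becomes sp2 in 14, so nothing has to control it. The selectivity needed is chemoselectivity: carbonylative over direct α-arylation is secured by the slow coupling of a 2,6-disubstituted arylpalladium compared with CO insertion, and C- over O-acylation is driven by the deprotonation of 12 to its chelated diketonate by the second equivalent of enolate, which is why 10 and the base are used twofold. Regiochemistry is not at stake because 4 bears iodine on the only carbon that was free, on the symmetry axis of ring A.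

Step 8
Reactants: 12 1-[5-(benzyloxy)-2,4-dimethoxyphenyl]-2-methoxy-3-[2,4,6-tris(benzyloxy)-3,5-dimethoxyphenyl]propane-1,3-dione
Product: 14 5,7-dihydroxy-2-(5-hydroxy-2,4-dimethoxyphenyl)-3,6,8-trimethoxy-4H-chromen-4-one (target), via tetrahydroxy diketone 13 (not isolated)
Conditions: H2 (1 atm), 10% Pd/C, EtOAc–AcOH, rt; filter under N2; then H2SO4 (cat.), AcOH, 80 °C
Reagents that add atoms: none
Why: Hydrogenolysis cleaves the four benzylic C–O bonds and leaves methyl ethers and aryl ketones intact; acid then promotes addition of a ring A hydroxyl ortho to the C4 carbonyl to the ring B carbonyl and loss of water (cyclodehydration of a 2-hydroxyaryl 1,3-diketone), closing ring C. The two ortho hydroxyls are equivalent and ring B has no ortho hydroxyl, so only one flavone can form; the symmetry of ring A also makes any acid-induced ring-opening and reclosure degenerate.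

## Compound list

1 | 1,3,5-tris(benzyloxy)benzene | c1ccc(COc2cc(OCc3ccccc3)cc(OCc3ccccc3)c2)cc1 | starting material
2 | 1,3,5-tris(benzyloxy)-2,4-dibromobenzene | Brc1c(OCc2ccccc2)cc(OCc2ccccc2)c(Br)c1OCc1ccccc1 | intermediate
3 | 1,3,5-tris(benzyloxy)-2,4-dimethoxybenzene | COc1c(OCc2ccccc2)cc(OCc2ccccc2)c(OC)c1OCc1ccccc1 | intermediate
4 | 1,3,5-tris(benzyloxy)-2-iodo-4,6-dimethoxybenzene | COc1c(OCc2ccccc2)c(I)c(OCc2ccccc2)c(OC)c1OCc1ccccc1 | intermediate
5 | 2,4-dimethoxybenzaldehyde | COc1ccc(C=O)c(OC)c1 | starting material
6 | 2,4-dimethoxyphenyl formate | COc1ccc(OC=O)c(OC)c1 | intermediate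
7 | 2,4-dimethoxyphenol | COc1ccc(O)c(OC)c1 | intermediate
8 | 1-(benzyloxy)-2,4-dimethoxybenzene | COc1ccc(OCc2ccccc2)c(OC)c1 | intermediate
9 | methoxyacetyl chloride | COCC(=O)Cl | starting material
10 | 1-[5-(benzyloxy)-2,4-dimethoxyphenyl]-2-methoxyethan-1-one | COCC(=O)c1cc(OCc2ccccc2)c(OC)cc1OC | intermediate
11 | carbon monoxide | [C-]#[O+] | starting material
12 | 1-[5-(benzyloxy)-2,4-dimethoxyphenyl]-2-methoxy-3-[2,4,6-tris(benzyloxy)-3,5-dimethoxyphenyl]propane-1,3-dione (racemic, enolisable) | COC(C(=O)c1cc(OCc2ccccc2)c(OC)cc1OC)C(=O)c1c(OCc2ccccc2)c(OC)c(OCc2ccccc2)c(OC)c1OCc1ccccc1 | intermediate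
13 | 1-(5-hydroxy-2,4-dimethoxyphenyl)-2-methoxy-3-(2,4,6-trihydroxy-3,5-dimethoxyphenyl)propane-1,3-dione (racemic, enolisable) | COC(C(=O)c1cc(O)c(OC)cc1OC)C(=O)c1c(O)c(OC)c(O)c(OC)c1O | intermediate
14 | 5,7-dihydroxy-2-(5-hydroxy-2,4-dimethoxyphenyl)-3,6,8-trimethoxy-4H-chromen-4-one | COc1cc(OC)c(-c2oc3c(OC)c(O)c(OC)c(O)c3c(=O)c2OC)cc1O | target

## Step count and least certain steps

Total step count: 8. Longest linear sequence: 5 steps (1 to 14 through 2, 3, 4 and 12; equally 5 to 14 through 7, 8, 10 and 12).

**Step 7 (key step).** The catalytic cycle is most likely to stall at oxidative addition: the iodide is very electron-rich and has two ortho substituents, and CO competes for zerovalent palladium. Reduction of the C–I bond, O-acylation of the enolate, and cyclopalladation onto an ortho benzyl group are further ways to lose material.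
Fallback: it sets out from 3 (with 10) and returns at 12. Vilsmeier formylation of 3 (POCl3, DMF) at its only ring CH would give 2,4,6-tris(benzyloxy)-3,5-dimethoxybenzaldehyde F1. Aldol addition of the lithium enolate of 10 (LiN(SiMe3)2, THF, −78 °C) to F1 would give 1-[5-(benzyloxy)-2,4-dimethoxyphenyl]-3-hydroxy-2-methoxy-3-[2,4,6-tris(benzyloxy)-3,5-dimethoxyphenyl]propan-1-one F2 as a mixture of diastereomers. Oxidation of F2 with Dess–Martin periodinane would converge on 12. An aldehyde tolerates ortho crowding far better than an acyl chloride, and steps 3 and 7 are bypassed.

**Step 2.** Hydrodebromination may compete with substitution, because reductive loss of halogen from the aryl–copper intermediate is favoured at carbons flanked by two alkoxy groups. Exchange of the second bromide may also remain incomplete.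
Fallback: it sets out from 1 and returns at 3, replacing steps 1 and 2.
- Vilsmeier formylation of 1 would give 2,4,6-tris(benzyloxy)benzaldehyde F3.
- Baeyer–Villiger oxidation with mCPBA would give 2,4,6-tris(benzyloxy)phenyl formate F4, and methanolysis (K2CO3, MeOH) would give 2,4,6-tris(benzyloxy)phenol F5.
- Methylation (MeI, K2CO3, DMF) would give 1,3,5-tris(benzyloxy)-2-methoxybenzene F6.
- A second formylation at either of the two equivalent ring CH positions would give 2,4,6-tris(benzyloxy)-3-methoxybenzaldehyde F7.
- Oxidation would give 2,4,6-tris(benzyloxy)-3-methoxyphenyl formate F8, methanolysis would give 2,4,6-tris(benzyloxy)-3-methoxyphenol F9, and methylation of F9 would give 3.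

**Step 6.** The Lewis acid may induce loss of CO from the α-alkoxy acyl chloride, giving an alkylating methoxymethyl cation in place of the acylium ion. Loss of the benzyl protecting group at the Lewis acid is a second risk.
Fallback: it sets out from 8 (and 9) and returns at 10. Bromination of 8 with NBS in MeCN would give 1-(benzyloxy)-5-bromo-2,4-dimethoxybenzene F10, with the same regiochemistry as the acylation. 9 and N,O-dimethylhydroxylamine hydrochloride with pyridine would give N,2-dimethoxy-N-methylacetamide F11. Bromine–lithium exchange on F10 (n-BuLi, THF, −78 °C) and addition to F11 would give 10 without any Lewis acid.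

**Step 8.** Cleavage of the two benzyl ethers that flank the ketone may be slow. Forcing the hydrogenolysis risks reduction at a benzylic carbonyl, and the debenzylated polyphenol may oxidise in air before the ring closes.
Fallback: it sets out from 12 and returns at 13, with no new compound. The benzyl ethers of 12 would be cleaved with BCl3 and pentamethylbenzene as cation scavenger in CH2Cl2 at −78 °C, a temperature at which aryl methyl ethers should persist. The same acid treatment as in step 8 would then close ring C.

## Further compounds

F1 | step 7 | 2,4,6-tris(benzyloxy)-3,5-dimethoxybenzaldehyde | COc1c(OCc2ccccc2)c(C=O)c(OCc2ccccc2)c(OC)c1OCc1ccccc1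
F2 | step 7 | 1-[5-(benzyloxy)-2,4-dimethoxyphenyl]-3-hydroxy-2-methoxy-3-[2,4,6-tris(benzyloxy)-3,5-dimethoxyphenyl]propan-1-one (racemic mixture of diastereomers) | COC(C(=O)c1cc(OCc2ccccc2)c(OC)cc1OC)C(O)c1c(OCc2ccccc2)c(OC)c(OCc2ccccc2)c(OC)c1OCc1ccccc1
F3 | step 2 | 2,4,6-tris(benzyloxy)benzaldehyde | O=Cc1c(OCc2ccccc2)cc(OCc2ccccc2)cc1OCc1ccccc1
F4 | step 2 | 2,4,6-tris(benzyloxy)phenyl formate | O=COc1c(OCc2ccccc2)cc(OCc2ccccc2)cc1OCc1ccccc1
F5 | step 2 | 2,4,6-tris(benzyloxy)phenol | Oc1c(OCc2ccccc2)cc(OCc2ccccc2)cc1OCc1ccccc1
F6 | step 2 | 1,3,5-tris(benzyloxy)-2-methoxybenzene | COc1c(OCc2ccccc2)cc(OCc2ccccc2)cc1OCc1ccccc1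
F7 | step 2 | 2,4,6-tris(benzyloxy)-3-methoxybenzaldehyde | COc1c(OCc2ccccc2)cc(OCc2ccccc2)c(C=O)c1OCc1ccccc1
F8 | step 2 | 2,4,6-tris(benzyloxy)-3-methoxyphenyl formate | COc1c(OCc2ccccc2)cc(OCc2ccccc2)c(OC=O)c1OCc1ccccc1
F9 | step 2 | 2,4,6-tris(benzyloxy)-3-methoxyphenol | COc1c(OCc2ccccc2)cc(OCc2ccccc2)c(O)c1OCc1ccccc1
F10 | step 6 | 1-(benzyloxy)-5-bromo-2,4-dimethoxybenzene | COc1cc(OC)c(OCc2ccccc2)cc1Br
F11 | step 6 | N,2-dimethoxy-N-methylacetamide | COCC(=O)N(C)OC
F0 | step 8 | none | none
A1 | alternative 1 | 2,4-dimethoxybenzene-1,3,5-triol | COc1c(O)cc(O)c(OC)c1O
A2 | alternative 1 | ethyl 3-[5-(benzyloxy)-2,4-dimethoxyphenyl]-2-methoxy-3-oxopropanoate (racemic) | CCOC(=O)C(OC)C(=O)c1cc(OCc2ccccc2)c(OC)cc1OC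
A3 | alternative 1 | 2-[5-(benzyloxy)-2,4-dimethoxyphenyl]-5,7-dihydroxy-3,6,8-trimethoxy-4H-chromen-4-one | COc1cc(OC)c(-c2oc3c(OC)c(O)c(OC)c(O)c3c(=O)c2OC)cc1OCc1ccccc1
A4 | alternative 2 | 2,4-bis(benzyloxy)-6-{[5-(benzyloxy)-2,4-dimethoxybenzoyl]oxy}-3,5-dimethoxybenzoyl chloride | COc1c(OCc2ccccc2)c(OC)c(OC(=O)c2cc(OCc3ccccc3)c(OC)cc2OC)c(C(=O)Cl)c1OCc1ccccc1
A5 | alternative 2 | methoxymethylenetriphenylphosphorane | COC=P(c1ccccc1)(c1ccccc1)c1ccccc1
A6 | alternative 2 | 5,7-bis(benzyloxy)-2-[5-(benzyloxy)-2,4-dimethoxyphenyl]-3,6,8-trimethoxy-4H-chromen-4-one | COc1cc(OC)c(-c2oc3c(OC)c(OCc4ccccc4)c(OC)c(OCc4ccccc4)c3c(=O)c2OC)cc1OCc1ccccc1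
A7 | alternative 3 | 2-[5-(benzyloxy)-2,4-dimethoxyphenyl]-6-[2-(benzyloxy)-1,3-dimethoxy-4-oxocyclobut-2-en-1-yl]-3-methoxy-4H-pyran-4-one (racemic) | COc1cc(OC)c(-c2oc(C3(OC)C(=O)C(OC)=C3OCc3ccccc3)cc(=O)c2OC)cc1OCc1ccccc1
A8 | alternative 3 | 7-(benzyloxy)-2-[5-(benzyloxy)-2,4-dimethoxyphenyl]-5-hydroxy-3,6,8-trimethoxy-4H-chromen-4-one | COc1cc(OC)c(-c2oc3c(OC)c(OCc4ccccc4)c(OC)c(O)c3c(=O)c2OC)cc1OCc1ccccc1
A9 | alternative 3 | 3-(benzyloxy)-4-methoxycyclobut-3-ene-1,2-dione | COC1=C(OCc2ccccc2)C(=O)C1=O
A10 | alternative 3 | 2-[5-(benzyloxy)-2,4-dimethoxyphenyl]-3-methoxy-4H-pyran-4-one | COc1cc(OC)c(-c2occc(=O)c2OC)cc1OCc1ccccc1
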